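## Retrosynthetic overview

1. Last bond: C7–C8 (sp2–sp3). A vinyl bromide carrying ring A is joined to a lateral chloride on ring B by an enantioconvergent NiCl2·glyme/bis(oxazoline)-catalysed reductive coupling, which sets C8; one desilylation follows.
2. Ring A half: the C2–C3 bond comes from a vinylogous aldol of the twofold-symmetric 2,6-diethyl-3,5-dimethyl-4H-pyran-4-one (1) with a chiral aldehyde. Only one of its two identical ethyl arms reacts, and C2 and C3 are set in that step.
3. The chiral aldehyde (C3–C7, carrying C4 and C5) comes from a thiazolidinethione syn aldol with (E)-3-bromo-2-methylpropenal, made from propargyl alcohol by carboalumination.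
4. Ring B half: the same pyranone 1 is functionalised on both arms in turn, first by vinylogous aldol with propanal plus lipase resolution, then by lateral chlorination.
5. No ring is built: both pyranone rings enter intact with 1.

Chain atoms are numbered C1–C9 as in the non-6-en-2-yl name of the target; the ring B side-chain carbons are C2′ and C3′.

Assumption: 1 (heteroaromatic catalogue compound, otherwise one step from pentan-3-one and propanoic acid in polyphosphoric acid) and the acylated auxiliary 13 are bought, and the antipode of the bis(oxazoline) ligand in step 10 that gives 8R is fixed beforehand on a model coupling.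

## Route

Step 1
Reactants: 1 2,6-diethyl-3,5-dimethyl-4H-pyran-4-one; 2 propanal
Product: 5 (±)-anti-(2R*,3R*)-2-(6-ethyl-3,5-dimethyl-4-oxo-4H-pyran-2-yl)pentan-3-yl acetate, via sodium pyranone dienolate 3 (not isolated), via sodium aldolate 4 (not isolated)
Conditions: NaN(SiMe3)2 (0.95 equiv), THF, −78 °C; 2 (1.2 equiv), −78 °C; Ac2O (1.5 equiv), −78 → 0 °C; chromatography to remove the syn isomer
Reagents that add atoms: acetic anhydride CC(=O)OC(C)=O
Why: Vinylogous aldol reaction in which NaN(SiMe3)2 removes a proton from one of the two equivalent ethyl CH2 groups of 1, the extended sodium dienolate adds through its exocyclic carbon to propanal with the anti C2′/C3′ relationship expected for the open approach to this dienolate, and the reactive sodium aldolate is acetylated by Ac2O at low temperature before retro-aldol can occur, giving the racemic anti acetate.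

Step 2
Reactants: 5 (±)-anti acetate
Product: 6 2-ethyl-6-[(2R,3R)-3-hydroxypentan-2-yl]-3,5-dimethyl-4H-pyran-4-one
Conditions: Amano lipase PS (Burkholderia cepacia), pH 7 phosphate buffer/acetone 9:1, 30 °C, stopped near 45% conversion; chromatography
Reagents that add atoms: none
Why: Enzymatic kinetic resolution by hydrolysis, in which by the Kazlauskas rule the acetate with an R carbinol carbon (large group CH(Me)-pyranyl, medium group ethyl) is cleaved fast, so the (2R,3R)-alcohol is released, the (2S,3S)-acetate stays behind, and the absolute configuration of C2′ and C3′ is fixed.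

Step 3
Reactants: 6 (2R,3R)-alcohol
Product: 8 2-(1-chloroethyl)-6-[(2R,3R)-3-hydroxypentan-2-yl]-3,5-dimethyl-4H-pyran-4-one (both epimers at C–Cl), via dilithium alkoxide dienolate 7 (not isolated)
Conditions: LiN(SiMe3)2 (2.2 equiv), THF, −78 °C; C2Cl6 (1.1 equiv), −78 °C; aqueous work-up
Reagents that add atoms: hexachloroethane ClC(Cl)(Cl)C(Cl)(Cl)Cl
Why: Lateral enolate chlorination in which the first equivalent of base forms the C3′ alkoxide (it shields C2′–H and cannot eliminate), the second deprotonates the remaining ethyl CH2, and C2Cl6 chlorinates the exocyclic carbon; the C–Cl centre need not be controlled because step 10 passes through a planar radical.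

Step 4
Reactants: 9 prop-2-yn-1-ol
Product: 11 (E)-3-bromo-2-methylprop-2-en-1-ol, via dimethylalkenylalane 10 (not isolated)
Conditions: Me3Al (3 equiv), Cp2ZrCl2 (0.25 equiv), CH2Cl2, 0 °C → rt; NBS (1.2 equiv), THF, −30 → 0 °C; aqueous work-up
Reagents that add atoms: trimethylaluminium C[Al](C)C; N-bromosuccinimide O=C1CCC(=O)N1Br
Why: Negishi Cp2ZrCl2-catalysed carboalumination adds Me and Al syn across the alkyne (Me to the inner carbon), and bromodealumination with retention gives the E alkenyl bromide only.

Step 5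
Reactants: 11 (E)-3-bromo-2-methylprop-2-en-1-ol
Product: 12 (E)-3-bromo-2-methylprop-2-enal
Conditions: MnO2 (10 equiv), CH2Cl2, rt; filtered solution used directly
Reagents that add atoms: none
Why: Chemoselective allylic alcohol oxidation with activated MnO2, which does not isomerise the alkene.

Step 6
Reactants: 13 (S)-4-benzyl-3-propanoyl-1,3-thiazolidine-2-thione; 12 (E)-3-bromo-2-methylprop-2-enal
Product: 15 (2R,3R,4E)-1-[(4S)-4-benzyl-2-thioxo-1,3-thiazolidin-3-yl]-5-bromo-3-hydroxy-2,4-dimethylpent-4-en-1-one, via trichlorotitanium enolate 14 (not isolated)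
Conditions: TiCl4 (1.05 equiv), i-Pr2NEt (1.1 equiv), CH2Cl2, 0 → −78 °C; 12, −78 → 0 °C
Reagents that add atoms: none
Why: TiCl4-mediated Crimmins aldol with one equivalent of amine, in which the Z enolate reacts through the chelated (thiocarbonyl-bound) Zimmerman–Traxler transition state to give the non-Evans syn adduct, setting the future C4 and C5.

Step 7
Reactants: 15 syn aldol adduct
Product: 16 (2R,3R,4E)-1-[(4S)-4-benzyl-2-thioxo-1,3-thiazolidin-3-yl]-5-bromo-3-[(tert-butyldimethylsilyl)oxy]-2,4-dimethylpent-4-en-1-one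
Conditions: TBSOTf (1.3 equiv), 2,6-lutidine (2 equiv), CH2Cl2, 0 °C
Reagents that add atoms: tert-butyldimethylsilyl triflate CC(C)(C)[Si](C)(C)OS(=O)(=O)C(F)(F)F
Why: Standard silylation of a hindered secondary alcohol; the bulky non-chelating ether is needed for Felkin control in step 9 and blocks retro-aldol.

Step 8
Reactants: 16 silyl ether
Product: 17 (2R,3R,4E)-5-bromo-3-[(tert-butyldimethylsilyl)oxy]-2,4-dimethylpent-4-enal
Conditions: i-Bu2AlH (1.5 equiv), CH2Cl2, −78 °C; aqueous work-up; used at once
Reagents that add atoms: none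
Why: Direct reductive cleavage of the N-acylthiazolidinethione, where the chelated tetrahedral aluminate survives until work-up, so the aldehyde forms without over-reduction or α-epimerisation and the alkenyl bromide is untouched.

Step 9
Reactants: 1 2,6-diethyl-3,5-dimethyl-4H-pyran-4-one; 17 aldehyde
Product: 19 2-[(2S,3S,4S,5R,6E)-7-bromo-5-[(tert-butyldimethylsilyl)oxy]-3-hydroxy-4,6-dimethylhept-6-en-2-yl]-6-ethyl-3,5-dimethyl-4H-pyran-4-one, via lithium pyranone dienolate 18 (not isolated)
Conditions: 1 (1.5 equiv), LiN(SiMe3)2 (1.4 equiv), THF, −78 °C; 17, −78 °C, 1 h; aqueous work-up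
Reagents that add atoms: none
Why: Desymmetrising vinylogous aldol reaction in which the lithium dienolate from one ethyl arm of symmetric 1 adds to 17 under Felkin–Anh control (α-methyl, non-chelating β-silyloxy, bulky nucleophile), which sets C3 syn to the C4 methyl, while the anti preference of this dienolate sets C2.

Step 10
Reactants: 19 alkenyl bromide; 8 lateral chloride (1.5 equiv)
Product: 20 2-ethyl-6-[(2S,3S,4S,5R,6E,8R)-5-[(tert-butyldimethylsilyl)oxy]-3-hydroxy-8-{6-[(2R,3R)-3-hydroxypentan-2-yl]-3,5-dimethyl-4-oxo-4H-pyran-2-yl}-4,6-dimethylnon-6-en-2-yl]-3,5-dimethyl-4H-pyran-4-one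
Conditions: NiCl2·glyme (10 mol %), cyclopropane-1,1-diyl-bridged bis(indeno-oxazoline) ligand (11 mol %), Mn powder (3 equiv), NaI (0.5 equiv), DMA, 0 °C
Reagents that add atoms: none
Why: Proposed new method: low-valent nickel (from NiCl2·glyme and Mn) inserts into the alkenyl C–Br bond of 19 with retention of the E geometry, chloride 8 is reduced to a planar radical stabilised by the pyranone π system as a benzylic radical would be, the chiral alkenylnickel species captures it and reductive elimination forms C7–C8 with the ligand fixing C8 as R, so both C–Cl epimers converge and no base is present to epimerise the doubly activated C8–H; the closest known reaction type is the NiCl2·glyme/bis(oxazoline)-catalysed asymmetric reductive cross-coupling of vinyl bromides with racemic secondary benzylic chlorides.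

Step 11
Reactants: 20 silyl ether
Product: 21 target, 2-ethyl-6-[(2S,3S,4S,5R,6E,8R)-3,5-dihydroxy-8-{6-[(2R,3R)-3-hydroxypentan-2-yl]-3,5-dimethyl-4-oxo-4H-pyran-2-yl}-4,6-dimethylnon-6-en-2-yl]-3,5-dimethyl-4H-pyran-4-one
Conditions: HF·pyridine, pyridine/THF, 0 °C → rt
Reagents that add atoms: none
Why: Fluoride-driven silyl ether cleavage under buffered, non-basic conditions, so the base-sensitive C8 centre and the allylic alcohol are preserved.

## Compound list

1 | 2,6-diethyl-3,5-dimethyl-4H-pyran-4-one | CCc1oc(CC)c(C)c(=O)c1C | starting material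
2 | propanal | CCC=O | starting material
3 | sodium 6-ethyl-2-ethylidene-3,5-dimethyl-2H-pyran-4-olate (sodium dienolate of 1) | [Na+].CC=C1OC(CC)=C(C)C([O-])=C1C | intermediate
4 | sodium (2R*,3R*)-2-(6-ethyl-3,5-dimethyl-4-oxo-4H-pyran-2-yl)pentan-3-olate (racemic, one enantiomer drawn) | CCc1oc([C@H](C)[C@H]([O-])CC)c(C)c(=O)c1C.[Na+] | intermediate
5 | (±)-anti-(2R*,3R*)-2-(6-ethyl-3,5-dimethyl-4-oxo-4H-pyran-2-yl)pentan-3-yl acetate (racemic, one enantiomer drawn) | CCc1oc([C@H](C)[C@H](OC(C)=O)CC)c(C)c(=O)c1C | intermediate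
6 | 2-ethyl-6-[(2R,3R)-3-hydroxypentan-2-yl]-3,5-dimethyl-4H-pyran-4-one | CCc1oc([C@H](C)[C@H](O)CC)c(C)c(=O)c1C | intermediate
7 | dilithium salt of 6 (C3′ alkoxide and 6-ethylidene dienolate) | [Li+].[Li+].CC=C1OC([C@H](C)[C@H]([O-])CC)=C(C)C([O-])=C1C | intermediate
8 | 2-(1-chloroethyl)-6-[(2R,3R)-3-hydroxypentan-2-yl]-3,5-dimethyl-4H-pyran-4-one (both C–Cl epimers) | CC(Cl)c1oc([C@H](C)[C@H](O)CC)c(C)c(=O)c1C | intermediate
9 | prop-2-yn-1-ol | C#CCO | starting material
10 | dimethylaluminium (E)-3-(dimethylalumanyl)-2-methylprop-2-en-1-olate | C[Al](C)OC/C(C)=C/[Al](C)C | intermediate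
11 | (E)-3-bromo-2-methylprop-2-en-1-ol | OC/C(C)=C/Br | intermediate
12 | (E)-3-bromo-2-methylprop-2-enal | O=C/C(C)=C/Br | intermediate
13 | (S)-4-benzyl-3-propanoyl-1,3-thiazolidine-2-thione | CCC(=O)N1C(=S)SC[C@@H]1Cc1ccccc1 | starting material
14 | trichlorotitanium (Z)-enolate of 13 | C/C=C(\O[Ti](Cl)(Cl)Cl)N1C(=S)SC[C@@H]1Cc1ccccc1 | intermediate
15 | (2R,3R,4E)-1-[(4S)-4-benzyl-2-thioxo-1,3-thiazolidin-3-yl]-5-bromo-3-hydroxy-2,4-dimethylpent-4-en-1-one | Br/C=C(C)/[C@H](O)[C@@H](C)C(=O)N1C(=S)SC[C@@H]1Cc1ccccc1 | intermediate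
16 | (2R,3R,4E)-1-[(4S)-4-benzyl-2-thioxo-1,3-thiazolidin-3-yl]-5-bromo-3-[(tert-butyldimethylsilyl)oxy]-2,4-dimethylpent-4-en-1-one | Br/C=C(C)/[C@H](O[Si](C)(C)C(C)(C)C)[C@@H](C)C(=O)N1C(=S)SC[C@@H]1Cc1ccccc1 | intermediate
17 | (2R,3R,4E)-5-bromo-3-[(tert-butyldimethylsilyl)oxy]-2,4-dimethylpent-4-enal | Br/C=C(C)/[C@H](O[Si](C)(C)C(C)(C)C)[C@@H](C)C=O | intermediate
18 | lithium 6-ethyl-2-ethylidene-3,5-dimethyl-2H-pyran-4-olate (lithium dienolate of 1) | [Li+].CC=C1OC(CC)=C(C)C([O-])=C1C | intermediate
19 | 2-[(2S,3S,4S,5R,6E)-7-bromo-5-[(tert-butyldimethylsilyl)oxy]-3-hydroxy-4,6-dimethylhept-6-en-2-yl]-6-ethyl-3,5-dimethyl-4H-pyran-4-one | CCc1oc([C@@H](C)[C@@H](O)[C@H](C)[C@@H](O[Si](C)(C)C(C)(C)C)/C(C)=C/Br)c(C)c(=O)c1C | intermediate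
20 | C5-O-tert-butyldimethylsilyl ether of the target (2S,3S,4S,5R,6E,8R; 2′R,3′R) | CCc1oc([C@@H](C)[C@@H](O)[C@H](C)[C@@H](O[Si](C)(C)C(C)(C)C)/C(C)=C/[C@@H](C)c2oc([C@H](C)[C@H](O)CC)c(C)c(=O)c2C)c(C)c(=O)c1C | intermediate
21 | CNP0408419.8 | CCc1oc([C@@H](C)[C@@H](O)[C@H](C)[C@@H](O)/C(C)=C/[C@@H](C)c2oc([C@H](C)[C@H](O)CC)c(C)c(=O)c2C)c(C)c(=O)c1C | target

## Step count and risks

Total step count: 11. Longest linear sequence: 8 (steps 4 to 11); steps 1 to 3 form the second branch, which joins at step 10.

Steps most likely to fail: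

**Step 10 (NiCl2·glyme-catalysed coupling).** The pyranone-type chloride and the trisubstituted alkenyl bromide are both outside the proven scope, Mn may simply dechlorinate 8, and the C8 selectivity is untested. The fallback sets out from 6 and 19 and comes back at 20. Compound 6 is converted to 7 as in step 3 and transmetalated with ZnCl2 to the bis(chlorozinc) alkoxide dienolate of 6 F1. This is used in excess (2.5 equiv) and coupled with 19 under Pd(dba)2/P(t-Bu)3 in THF at rt, a Negishi-type alkenylation of a zinc enolate at its exocyclic carbon. That two-electron coupling is not enantioconvergent, so 20 forms together with its C8 epimer, the (8S)-epimer of 20 F2. The two are separated by preparative HPLC and only 20 goes on.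

**Step 9 (anti/Felkin vinylogous aldol).** The anti preference of the dienolate and the Felkin preference of a syn α-methyl-β-silyloxy aldehyde may both be only moderate. The fallback sets out from 1 and 17 and comes back at 19. Pyranone 1 is deprotonated as in step 9 and the dienolate 18 is trapped with TBSCl as the silyl dienol ether, tert-butyl[(6-ethyl-2-ethylidene-3,5-dimethyl-2H-pyran-4-yl)oxy]dimethylsilane F3. F3 is added to 17 with BF3·OEt2 in CH2Cl2 at −78 °C, a vinylogous Mukaiyama aldol through an open transition state in which Felkin control by the α-methyl group is normally at its strongest. Aqueous work-up removes the silyl group from the pyranone oxygen and gives 19.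

**Step 2 (lipase resolution).** An ethyl medium group and an α-branched large group may give a low rate or a low selectivity factor, and half of the material is lost by design. The fallback sets out from 2 and 3 and comes back at 6. Propanal 2 is α-chlorinated with NCS and a chiral secondary amine catalyst (the antipode giving R) to (R)-2-chloropropanal F4, kept in solution. Dienolate 3 adds to F4 under Cornforth control (3′,4′-anti) to give the chlorohydrin 6-[(2R,3S,4R)-4-chloro-3-hydroxypentan-2-yl]-2-ethyl-3,5-dimethyl-4H-pyran-4-one F5. Bu3SnH with AIBN in toluene at 80 °C replaces C–Cl by C–H and delivers 6 directly in enantioenriched form.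

Further compounds
F1 | step 10 | bis(chlorozinc) alkoxide dienolate of 6 | CC=C1OC([C@H](C)[C@H](O[Zn]Cl)CC)=C(C)C(O[Zn]Cl)=C1C
F2 | step 10 | (8S)-epimer of 20 | CCc1oc([C@@H](C)[C@@H](O)[C@H](C)[C@@H](O[Si](C)(C)C(C)(C)C)/C(C)=C/[C@H](C)c2oc([C@H](C)[C@H](O)CC)c(C)c(=O)c2C)c(C)c(=O)c1C
F3 | step 9 | tert-butyl[(6-ethyl-2-ethylidene-3,5-dimethyl-2H-pyran-4-yl)oxy]dimethylsilane | CC=C1OC(CC)=C(C)C(O[Si](C)(C)C(C)(C)C)=C1C
F4 | step 2 | (R)-2-chloropropanal | C[C@@H](Cl)C=O
F5 | step 2 | 6-[(2R,3S,4R)-4-chloro-3-hydroxypentan-2-yl]-2-ethyl-3,5-dimethyl-4H-pyran-4-one | CCc1oc([C@H](C)[C@H](O)[C@@H](C)Cl)c(C)c(=O)c1C
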